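**Retrosynthetic overview**

1. Target ⇐ 8α-ester 43 (Mitsunobu inversion of 8β-alcohol 39) ⇐ α-methylene trans-lactone 37 ⇐ keto-lactone 31; the end game only adjusts C-14 (acetate), C-15 (enal) and the side-chain OH.
2. γ-Lactone (formed last) ⇐ C-7 alkylation of the regiodefined C-7=C-8 enol silane 27, then lactonisation onto O-6.
3. Cyclohexane ⇐ C-9–C-10 bond by Ireland–Claisen ring contraction of δ-lactone 22. The feature used: quaternary C-10 carries a one-carbon oxygenated branch (C-14) and a vinyl group and lies 1,3 to oxygenated C-8 through C-9. So C-14 can be the carbonyl of a temporary six-membered lactone ring C-14–O–C-7–C-6–C-5–C-10, the vinyl group the tail of its dienolate, and C-8=C-9 a 2-silyloxyallyl arm on C-7.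
4. δ-Lactone 22 ⇐ dihydropyranone 12 by anti cuprate addition (sets C-5), acetaldehyde aldol and dehydration; 12 ⇐ Brown alkoxyallylation of methacrolein (sets C-6, C-7), acrylation, ring-closing metathesis, ozonolysis.
5. Ring order: dihydropyranone (temporary) → cyclohexene (key step; the pyranone ring is opened in the same event) → γ-lactone.

Key step: step 10

Remark: locants C-1 to C-15 follow elemane numbering (C-10 quaternary ring carbon, C-14 its CH2O branch, C-1/C-2 vinyl, C-5 ring CH bearing the C-4(=C-3)–C-15 unit, C-6 O-bearing CH, C-7 ring CH bearing C-11/C-12/C-13, C-8 acyloxy CH, C-9 ring CH2); β is the face of C-14; compounds 9–24 are numbered as pyranones; MOM = methoxymethyl, PMB = 4-methoxybenzyl, TBS = tert-butyldimethylsilyl, TBDPS = tert-butyldiphenylsilyl, TES = triethylsilyl.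

**Step 1**
Reactants: 1 prop-2-en-1-ol
Product: 2 3-(methoxymethoxy)prop-1-ene
Conditions: MOMCl, iPr2NEt, CH2Cl2, 0 °C to rt
Reagents that add atoms: chloromethyl methyl ether, COCCl
Why: O-alkylation of a primary alcohol by a reactive α-chloro ether (MOM protection) should be clean and creates no stereocenter.

**Step 2**
Reactants: 2 3-(methoxymethoxy)prop-1-ene, 3 2-methylprop-2-enal
Product: 7 (3R,4R)-4-(methoxymethoxy)-2-methylhexa-1,5-dien-3-ol, via lithiated allyl ether 4 (not isolated), via allylborane 5 (not isolated), via borinate ester 6 (not isolated)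
Conditions: s-BuLi, THF, −78 °C; (−)-Ipc2BOMe; BF3·OEt2; 3, −78 °C; NaOH, H2O2, 0 °C to rt
Reagents that add atoms: none
Why: Brown asymmetric γ-alkoxyallylboration: the chelated Z-allyl anion gives the Z-allylborane, whose chair Zimmerman–Traxler transition state delivers the syn relationship, and the isopinocampheyl groups from (+)-α-pinene select the aldehyde face to give the (3R,4R) pair (C-7 carbinol, C-6 ether).

**Step 3**
Reactants: 7 (3R,4R)-4-(methoxymethoxy)-2-methylhexa-1,5-dien-3-ol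
Product: 8 (3R,4R)-4-(methoxymethoxy)-2-methylhexa-1,5-dien-3-yl prop-2-enoate
Conditions: CH2=CHCOCl, Et3N, DMAP (cat.), CH2Cl2, −20 to 0 °C
Reagents that add atoms: acryloyl chloride, C=CC(Cl)=O
Why: DMAP-catalysed O-acylation of a secondary alcohol with an acid chloride leaves both stereocenters untouched.

**Step 4**
Reactants: 8 (3R,4R)-4-(methoxymethoxy)-2-methylhexa-1,5-dien-3-yl prop-2-enoate
Product: 9 (5R,6R)-5-(methoxymethoxy)-6-(prop-1-en-2-yl)-5,6-dihydro-2H-pyran-2-one
Conditions: second-generation Grubbs catalyst RuCl2(=CHPh)(PCy3)(H2IMes) (5 mol %), CH2Cl2 (0.01 M), 40 °C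
Reagents that add atoms: none
Why: Ring-closing metathesis between the acrylate and the monosubstituted vinyl group should give the six-membered unsaturated lactone, because the 1,1-disubstituted isopropenyl group initiates much more slowly and would close only a five-membered ring.

**Step 5**
Reactants: 9 (5R,6R)-5-(methoxymethoxy)-6-(prop-1-en-2-yl)-5,6-dihydro-2H-pyran-2-one
Product: 11 (5R,6S)-6-acetyl-5-(methoxymethoxy)-5,6-dihydro-2H-pyran-2-one, via ozonide 10 (not isolated)
Conditions: O3, CH2Cl2, −78 °C (Sudan Red 7B end point); Me2S, −78 °C to rt; used crude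
Reagents that add atoms: ozone, [O-][O+]=O
Why: Ozonolysis with reductive work-up should cleave the electron-rich isopropenyl alkene far faster than the electron-poor conjugated lactone alkene, giving the methyl ketone without touching the stereocenters.

**Step 6**
Reactants: 11 (5R,6S)-6-acetyl-5-(methoxymethoxy)-5,6-dihydro-2H-pyran-2-one
Product: 12 (5R,6S)-6-[1-(tert-butyldimethylsilyloxy)ethenyl]-5-(methoxymethoxy)-5,6-dihydro-2H-pyran-2-one
Conditions: TBSOTf, Et3N, CH2Cl2, −78 °C
Reagents that add atoms: tert-butyldimethylsilyl trifluoromethanesulfonate, CC(C)(C)[Si](C)(C)OS(=O)(=O)C(F)(F)F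
Why: Soft enolisation (silyl triflate, amine) deprotonates the O-silylated ketone at the unhindered CH3 to give the terminal enol silane, which masks the ketone so that C-6 can no longer epimerise or lose the neighbouring OMOM group in the basic steps that follow.

**Step 7**
Reactants: 13 2,3-dibromoprop-1-ene, 14 (4-methoxyphenyl)methanol
Product: 16 1-{[(2-bromoprop-2-en-1-yl)oxy]methyl}-4-methoxybenzene, via sodium alkoxide 15 (not isolated)
Conditions: NaH, THF–DMF, 0 °C to rt
Reagents that add atoms: none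
Why: Williamson ether synthesis at the allylic bromide; the vinylic bromide does not react.

**Step 8**
Reactants: 12 (5R,6S)-6-[1-(tert-butyldimethylsilyloxy)ethenyl]-5-(methoxymethoxy)-5,6-dihydro-2H-pyran-2-one, 16 1-{[(2-bromoprop-2-en-1-yl)oxy]methyl}-4-methoxybenzene
Product: 20 (3R,4R,5R,6S)-3-(1-hydroxyethyl)-4-{3-[(4-methoxybenzyl)oxy]prop-1-en-2-yl}-5-(methoxymethoxy)-6-[1-(TBS-oxy)ethenyl]tetrahydro-2H-pyran-2-one (carbinol epimers), via vinyllithium 17 (not isolated), via Gilman cuprate 18 (not isolated), via lithium enolate 19 (not isolated)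
Conditions: 16 (2 equiv), t-BuLi, Et2O, −78 °C; CuBr·SMe2, −78 to −50 °C; 12, −78 °C; CH3CHO, −78 °C; NH4Cl (aq)
Reagents that add atoms: acetaldehyde, CC=O
Why: Bromine–lithium exchange and Gilman cuprate conjugate addition: the reagent should add to C-4 of the dihydropyranone anti to the two cis substituents at C-5 and C-6, setting the new center (C-5 of the target) trans to the OMOM group, and the enolate is trapped in an aldol reaction with acetaldehyde whose carbinol configuration is irrelevant.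

**Step 9**
Reactants: 20 aldol adduct (as above)
Product: 22 (3E,4S,5R,6S)-3-ethylidene-4-{3-[(4-methoxybenzyl)oxy]prop-1-en-2-yl}-5-(methoxymethoxy)-6-[1-(TBS-oxy)ethenyl]tetrahydro-2H-pyran-2-one, via mesylate 21 (not isolated)
Conditions: MsCl, Et3N, CH2Cl2, 0 °C; then DBU, 0 °C to rt
Reagents that add atoms: none
Why: Mesylation and E1cB elimination should convert both carbinol epimers into the conjugated ethylidene lactone; the enol silane and the ring stereocenters carry no acidic hydrogen.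

**Step 10**
Reactants: 22 ethylidene δ-lactone (as above)
Product: 26 cyclohexene alcohol: C-10 β-CH2OH and α-vinyl, C-5 β-[3-(PMB-oxy)prop-1-en-2-yl], C-6 α-OMOM, C-7=C-8 enol TBS ether, via lithium dienolate 23 (not isolated), via bis-silyl ketene acetal 24 (not isolated), via silyl ester 25 (not isolated)
Conditions: LiN(iPr)2, THF–HMPA, −78 °C; TBSCl, −78 to 0 °C; toluene, 90 °C; then LiAlH4, 0 °C; KNaC4H4O6 (aq)
Reagents that add atoms: none
Why: γ-Deprotonation of the ethylidene lactone and O-silylation give the cyclic vinyl ketene acetal 24, whose array C-10=C-14–O–C-7–C-8=C-9 undergoes a concerted [3,3] shift that forms C-9–C-10 and breaks O–C-7, after which LiAlH4 reduces the silyl ester 25 in the same flask. The closest known reaction type is the Ireland–Claisen ring contraction of alkenyl-lactone silyl ketene acetals to cycloalkenecarboxylic acids, combined with the α-selective Claisen rearrangement of ester dienolates. The six-membered carbocycle closes through a boat-like transition state shaped like bicyclo[2.2.2]octane, in which the lactone bridges the two ends of the pericyclic array and its C-5–C-6 unit becomes part of the new ring. The only new stereocenter, quaternary C-10, is controlled by the C-7 carbinol center, which is destroyed: C-9 can reach C-10 only on the lactone face that carries the C-7 arm, so C-14 ends cis to the C-5 branch and trans to O-6, and the vinyl group on the opposite face. The step needs deprotonation at the ethylidene CH3 and bonding at the α- rather than the γ-carbon of the dienolate; the CH3 is the only acidic position once the ketone is masked as its enol silane, and only the α-carbon lies in the cyclic six-electron array. The migrating terminus leaves as a regiodefined C-7=C-8 enol silane that later directs the C-7 alkylation.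

**Step 11**
Reactants: 26 cyclohexene alcohol
Product: 27 14-O-TBDPS ether of 26
Conditions: TBDPSCl, imidazole, DMAP (cat.), DMF, 40 °C
Reagents that add atoms: tert-butyl(chloro)diphenylsilane, CC(C)(C)[Si](Cl)(c1ccccc1)c1ccccc1
Why: Silylation of the neopentyl primary alcohol under mild base leaves the enol silane intact and prevents hemiketal formation between the axial C-14 OH and the later C-8 ketone.

**Step 12**
Reactants: 27 14-O-TBDPS enol silane
Product: 29 keto ester: 8-oxo, 7β-CH2CO2Et (7αH), 6α-OMOM, 5β-[3-(PMB-oxy)prop-1-en-2-yl], 10β-CH2OTBDPS, 10α-vinyl, via C-7 epimer mixture 28 (not isolated)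
Conditions: BrCH2CO2Et, fac-Ir(ppy)3 (1 mol %), 2,6-lutidine, MeCN–H2O, blue LEDs, rt; then DBU (0.2 equiv), CH2Cl2, rt
Reagents that add atoms: ethyl bromoacetate, CCOC(=O)CBr
Why: Visible-light photoredox α-alkylation of a silyl enol ether: the electrophilic ethoxycarbonylmethyl radical adds to C-7, the electron-rich terminus fixed by the Claisen step, oxidation and loss of silicon give the ketone, and DBU equilibration through the enol should put the new C-7 substituent equatorial, trans to the C-6 OMOM group.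

**Step 13**
Reactants: 29 keto ester
Product: 31 trans-fused keto-lactone: 12,6α-olide with C-11 H2, 8-oxo, 14-OTBDPS, 15-OPMB (5αH,6βH,7αH), via hydroxy ester 30 (not isolated)
Conditions: Me2BBr, CH2Cl2, −78 °C; NaHCO3 (aq), THF; then TsOH·H2O (cat.), CH2Cl2, rt
Reagents that add atoms: none
Why: Lewis-acid cleavage of the MOM acetal at −78 °C spares the silyl and PMB ethers, and acid-catalysed lactonisation of the γ-hydroxy ester gives the trans-fused lactone because the C-6 OH and the C-7 CH2CO2Et are trans-diequatorial and lactonisation is faster than enolisation at rt.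

**Step 14**
Reactants: 31 keto-lactone
Product: 33 8β-(TES-oxy) lactone (8αH), via lithium alkoxide 32 (not isolated)
Conditions: Li[HB(s-Bu)3], THF, −78 °C; then TESOTf, −78 to −20 °C
Reagents that add atoms: triethylsilyl trifluoromethanesulfonate, CC[Si](CC)(CC)OS(=O)(=O)C(F)(F)F
Why: The bulky trialkylborohydride attacks the C-8 ketone from the equatorial α direction, away from the syn-axial C-14 branch, giving the axial 8β-alkoxide, which is silylated in situ before it can translactonise onto C-12.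

**Step 15**
Reactants: 33 8β-(TES-oxy) lactone
Product: 37 8β-(TES-oxy)-14-(TBDPS-oxy)-15-(PMB-oxy)elema-1,3,11(13)-trien-12,6α-olide, via lithium enolate 34 (not isolated), via Mannich base 35 (not isolated), via ammonium iodide 36 (not isolated)
Conditions: LiN(iPr)2, THF, −78 °C; CH2=NMe2+ I−, −78 to 0 °C; MeI, MeOH, rt; NaHCO3 (aq), CH2Cl2, rt
Reagents that add atoms: N,N-dimethylmethyleneiminium iodide (Eschenmoser's salt), C=[N+](C)C.[I-]
Why: Lactone α-methylenation by enolate Mannich reaction, N-methylation and E1cB loss of trimethylamine; the lactone CH2 is the only enolisable position in 33.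

**Step 16**
Reactants: 37 α-methylene lactone bis-silyl ether
Product: 38 8β,14-dihydroxy-15-(PMB-oxy)elema-1,3,11(13)-trien-12,6α-olide
Conditions: HF·pyridine, pyridine, THF, 0 to 40 °C
Reagents that add atoms: none
Why: Fluoride desilylation removes the TES and TBDPS ethers while the PMB ether, the lactone and the alkenes are inert to buffered HF.

**Step 17**
Reactants: 38 diol
Product: 39 14-acetoxy-8β-hydroxy-15-(PMB-oxy)elema-1,3,11(13)-trien-12,6α-olide
Conditions: Ac2O (1.1 equiv), 2,4,6-collidine, CH2Cl2, −20 °C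
Reagents that add atoms: acetic anhydride, CC(=O)OC(C)=O
Why: Selective acylation of the primary C-14 alcohol should be possible because the secondary 8β-OH is axial and flanked by the ring fusion.

**Step 18**
Reactants: 40 ethyl 2-(hydroxymethyl)prop-2-enoate
Product: 41 ethyl 2-{[(tert-butyldimethylsilyl)oxy]methyl}prop-2-enoate
Conditions: TBSCl, imidazole, DMF, 0 °C to rt
Reagents that add atoms: tert-butyl(chloro)dimethylsilane, CC(C)(C)[Si](C)(C)Cl
Why: Standard silylation of a primary allylic alcohol.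

**Step 19**
Reactants: 41 ethyl 2-{[(tert-butyldimethylsilyl)oxy]methyl}prop-2-enoate
Product: 42 2-{[(tert-butyldimethylsilyl)oxy]methyl}prop-2-enoic acid
Conditions: LiOH, THF–H2O, 0 °C; HCl (aq) to pH 4
Reagents that add atoms: lithium hydroxide, [Li+].[OH-]
Why: Saponification of the ethyl ester; a primary TBS ether survives cold aqueous LiOH and a brief mild acidification.

**Step 20**
Reactants: 39 14-acetoxy-8β-hydroxy lactone, 42 2-{[(tert-butyldimethylsilyl)oxy]methyl}prop-2-enoic acid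
Product: 43 14-acetoxy-8α-{2-[(TBS-oxy)methyl]acryloyloxy}-15-(PMB-oxy)elema-1,3,11(13)-trien-12,6α-olide
Conditions: PPh3, DIAD, toluene, 0 °C to rt
Reagents that add atoms: none
Why: Mitsunobu esterification: the carboxylate displaces the axial 8β-alkoxyphosphonium group from the unhindered equatorial side with inversion, setting the 8α ester of the target.

**Step 21**
Reactants: 43 8α-ester
Product: 44 14-acetoxy-15-hydroxy-8α-{2-[(TBS-oxy)methyl]acryloyloxy}elema-1,3,11(13)-trien-12,6α-olide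
Conditions: DDQ, CH2Cl2–pH 7 buffer, 0 °C
Reagents that add atoms: none
Why: Oxidative cleavage of the electron-rich PMB ether by DDQ; silyl ether, esters and electron-poor alkenes are inert.

**Step 22**
Reactants: 44 C-15 allylic alcohol
Product: 45 14-acetoxy-15-oxo-8α-{2-[(TBS-oxy)methyl]acryloyloxy}elema-1,3,11(13)-trien-12,6α-olide
Conditions: MnO2, CH2Cl2, rt
Reagents that add atoms: none
Why: MnO2 oxidation of the only free hydroxyl, an allylic primary alcohol, to the 2-substituted acrolein under neutral conditions.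

**Step 23**
Reactants: 45 silylated enal
Product: 46 14-acetoxy-8α-[2-(hydroxymethyl)acryloyloxy]-15-oxoelema-1,3,11(13)-trien-12,6α-olide (CNP0185525.1)
Conditions: HF·pyridine, pyridine, THF, 0 °C
Reagents that add atoms: none
Why: Buffered fluoride desilylation of the primary TBS ether; acetate, enal, acrylate and α-methylene lactone tolerate these conditions.

**Compound list**

1 | prop-2-en-1-ol | C=CCO | starting material
2 | 3-(methoxymethoxy)prop-1-ene | C=CCOCOC | intermediate
3 | 2-methylprop-2-enal (methacrolein) | CC(=C)C=O | starting material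
4 | (Z)-3-(methoxymethoxy)allyllithium (not isolated) | [Li]C/C=C\OCOC | intermediate
5 | (Z)-[3-(methoxymethoxy)allyl]bis(isopinocampheyl)borane, isopinocampheyl groups from (+)-α-pinene (not isolated) | COCO/C=C\CB([C@@H]1C[C@@H]2C[C@H]([C@H]1C)C2(C)C)[C@@H]1C[C@@H]2C[C@H]([C@H]1C)C2(C)C | intermediate
6 | bis(isopinocampheyl)borinate ester of 7 (not isolated) | CC(=C)[C@@H](OB([C@@H]1C[C@@H]2C[C@H]([C@H]1C)C2(C)C)[C@@H]1C[C@@H]2C[C@H]([C@H]1C)C2(C)C)[C@H](OCOC)C=C | intermediate
7 | (3R,4R)-4-(methoxymethoxy)-2-methylhexa-1,5-dien-3-ol | CC(=C)[C@@H](O)[C@H](OCOC)C=C | intermediate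
8 | (3R,4R)-4-(methoxymethoxy)-2-methylhexa-1,5-dien-3-yl prop-2-enoate | C=CC(=O)O[C@H](C(C)=C)[C@H](OCOC)C=C | intermediate
9 | (5R,6R)-5-(methoxymethoxy)-6-(prop-1-en-2-yl)-5,6-dihydro-2H-pyran-2-one | CC(=C)[C@H]1OC(=O)C=C[C@H]1OCOC | intermediate
10 | secondary ozonide (1,2,4-trioxolane) of the isopropenyl group of 9 (not isolated) | CC2(OOCO2)[C@H]1OC(=O)C=C[C@H]1OCOC | intermediate
11 | (5R,6S)-6-acetyl-5-(methoxymethoxy)-5,6-dihydro-2H-pyran-2-one | CC(=O)[C@H]1OC(=O)C=C[C@H]1OCOC | intermediate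
12 | (5R,6S)-6-[1-(tert-butyldimethylsilyloxy)ethenyl]-5-(methoxymethoxy)-5,6-dihydro-2H-pyran-2-one | C=C(O[Si](C)(C)C(C)(C)C)[C@H]1OC(=O)C=C[C@H]1OCOC | intermediate
13 | 2,3-dibromoprop-1-ene | C=C(Br)CBr | starting material
14 | (4-methoxyphenyl)methanol | COc1ccc(CO)cc1 | starting material
15 | sodium (4-methoxyphenyl)methanolate (not isolated) | [Na+].[O-]Cc1ccc(OC)cc1 | intermediate
16 | 1-{[(2-bromoprop-2-en-1-yl)oxy]methyl}-4-methoxybenzene | C=C(Br)COCc1ccc(OC)cc1 | intermediate
17 | {3-[(4-methoxybenzyl)oxy]prop-1-en-2-yl}lithium (not isolated) | [Li]C(=C)COCc1ccc(OC)cc1 | intermediate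
18 | lithium bis{3-[(4-methoxybenzyl)oxy]prop-1-en-2-yl}cuprate (not isolated) | [Li+].C=C(COCc1ccc(OC)cc1)[Cu-]C(=C)COCc1ccc(OC)cc1 | intermediate
19 | lithium enolate of the conjugate adduct of 12 (not isolated) | C=C(O[Si](C)(C)C(C)(C)C)[C@H]1OC(O[Li])=C[C@H](C(=C)COCc2ccc(OC)cc2)[C@H]1OCOC | intermediate
20 | (3R,4R,5R,6S)-3-(1-hydroxyethyl)-4-{3-[(4-methoxybenzyl)oxy]prop-1-en-2-yl}-5-(methoxymethoxy)-6-[1-(TBS-oxy)ethenyl]tetrahydro-2H-pyran-2-one, carbinol epimers | C=C(O[Si](C)(C)C(C)(C)C)[C@H]1OC(=O)[C@@H](C(C)O)[C@H](C(=C)COCc2ccc(OC)cc2)[C@H]1OCOC | intermediate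
21 | methanesulfonate of 20 (not isolated) | C=C(O[Si](C)(C)C(C)(C)C)[C@H]1OC(=O)[C@@H](C(C)OS(C)(=O)=O)[C@H](C(=C)COCc2ccc(OC)cc2)[C@H]1OCOC | intermediate
22 | (3E,4S,5R,6S)-3-ethylidene-4-{3-[(4-methoxybenzyl)oxy]prop-1-en-2-yl}-5-(methoxymethoxy)-6-[1-(TBS-oxy)ethenyl]tetrahydro-2H-pyran-2-one | C=C(O[Si](C)(C)C(C)(C)C)[C@H]1OC(=O)/C(=C/C)[C@H](C(=C)COCc2ccc(OC)cc2)[C@H]1OCOC | intermediate
23 | lithium dienolate of 22, 3-vinyl-5,6-dihydro-4H-pyran-2-olate (not isolated) | C=CC1=C(O[Li])O[C@H](C(=C)O[Si](C)(C)C(C)(C)C)[C@H](OCOC)[C@H]1C(=C)COCc1ccc(OC)cc1 | intermediate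
24 | 2-(TBS-oxy)-3-vinyl-5,6-dihydro-4H-pyran from 22, cyclic vinyl ketene acetal (not isolated) | C=CC1=C(O[Si](C)(C)C(C)(C)C)O[C@H](C(=C)O[Si](C)(C)C(C)(C)C)[C@H](OCOC)[C@H]1C(=C)COCc1ccc(OC)cc1 | intermediate
25 | TBS ester of the ring-contracted acid: C-10 β-CO2TBS and α-vinyl, otherwise as 26 (not isolated) | CC(C)(C)[Si](C)(C)OC(=O)[C@@]1(C=C)CC(O[Si](C)(C)C(C)(C)C)=C[C@H](OCOC)[C@H]1C(=C)COCc1ccc(OC)cc1 | intermediate
26 | cyclohexene alcohol: C-10 β-CH2OH and α-vinyl, C-5 β-[3-(PMB-oxy)prop-1-en-2-yl] (5αH), C-6 α-OMOM, C-7=C-8 enol TBS ether | OC[C@@]1(C=C)CC(O[Si](C)(C)C(C)(C)C)=C[C@H](OCOC)[C@H]1C(=C)COCc1ccc(OC)cc1 | intermediate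
27 | 14-O-TBDPS ether of 26 | CC(C)(C)[Si](OC[C@@]1(C=C)CC(O[Si](C)(C)C(C)(C)C)=C[C@H](OCOC)[C@H]1C(=C)COCc1ccc(OC)cc1)(c1ccccc1)c1ccccc1 | intermediate
28 | keto ester as C-7 epimer mixture, otherwise as 29 (not isolated) | CCOC(=O)CC1C(=O)C[C@](C=C)(CO[Si](c2ccccc2)(c2ccccc2)C(C)(C)C)[C@H](C(=C)COCc2ccc(OC)cc2)[C@H]1OCOC | intermediate
29 | keto ester: 8-oxo, 7β-CH2CO2Et (7αH), 6α-OMOM, 5β-[3-(PMB-oxy)prop-1-en-2-yl], 10β-CH2OTBDPS, 10α-vinyl | CCOC(=O)C[C@@H]1C(=O)C[C@](C=C)(CO[Si](c2ccccc2)(c2ccccc2)C(C)(C)C)[C@H](C(=C)COCc2ccc(OC)cc2)[C@H]1OCOC | intermediate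
30 | 6α-hydroxy keto ester, 29 without the MOM group (not isolated) | CCOC(=O)C[C@@H]1C(=O)C[C@](C=C)(CO[Si](c2ccccc2)(c2ccccc2)C(C)(C)C)[C@H](C(=C)COCc2ccc(OC)cc2)[C@H]1O | intermediate
31 | trans-fused keto-lactone: 12,6α-olide with C-11 H2, 8-oxo, 14-OTBDPS, 15-OPMB (5αH,6βH,7αH) | C=C[C@]1(CO[Si](c3ccccc3)(c3ccccc3)C(C)(C)C)CC(=O)[C@H]2CC(=O)O[C@@H]2[C@H]1C(=C)COCc1ccc(OC)cc1 | intermediate
32 | lithium 8β-alkoxide from 31 (not isolated) | C=C[C@]1(CO[Si](c3ccccc3)(c3ccccc3)C(C)(C)C)C[C@@H](O[Li])[C@H]2CC(=O)O[C@@H]2[C@H]1C(=C)COCc1ccc(OC)cc1 | intermediate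
33 | 8β-(TES-oxy) lactone with C-11 H2, 14-OTBDPS, 15-OPMB | C=C[C@]1(CO[Si](c3ccccc3)(c3ccccc3)C(C)(C)C)C[C@@H](O[Si](CC)(CC)CC)[C@H]2CC(=O)O[C@@H]2[C@H]1C(=C)COCc1ccc(OC)cc1 | intermediate
34 | lithium enolate of 33, C-11=C-12(OLi) (not isolated) | C=C[C@]1(CO[Si](c3ccccc3)(c3ccccc3)C(C)(C)C)C[C@@H](O[Si](CC)(CC)CC)[C@H]2C=C(O[Li])O[C@@H]2[C@H]1C(=C)COCc1ccc(OC)cc1 | intermediate
35 | 11-(dimethylaminomethyl) lactone, C-11 epimers (not isolated) | C=C[C@]1(CO[Si](c3ccccc3)(c3ccccc3)C(C)(C)C)C[C@@H](O[Si](CC)(CC)CC)[C@H]2C(CN(C)C)C(=O)O[C@@H]2[C@H]1C(=C)COCc1ccc(OC)cc1 | intermediate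
36 | 11-(trimethylammoniomethyl) lactone iodide (not isolated) | C=C[C@]1(CO[Si](c3ccccc3)(c3ccccc3)C(C)(C)C)C[C@@H](O[Si](CC)(CC)CC)[C@H]2C(C[N+](C)(C)C)C(=O)O[C@@H]2[C@H]1C(=C)COCc1ccc(OC)cc1.[I-] | intermediate
37 | 8β-(TES-oxy)-14-(TBDPS-oxy)-15-(PMB-oxy)elema-1,3,11(13)-trien-12,6α-olide (5αH,6βH,7αH) | C=C[C@]1(CO[Si](c3ccccc3)(c3ccccc3)C(C)(C)C)C[C@@H](O[Si](CC)(CC)CC)[C@H]2C(=C)C(=O)O[C@@H]2[C@H]1C(=C)COCc1ccc(OC)cc1 | intermediate
38 | 8β,14-dihydroxy-15-(PMB-oxy)elema-1,3,11(13)-trien-12,6α-olide | C=C[C@]1(CO)C[C@@H](O)[C@H]2C(=C)C(=O)O[C@@H]2[C@H]1C(=C)COCc1ccc(OC)cc1 | intermediate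
39 | 14-acetoxy-8β-hydroxy-15-(PMB-oxy)elema-1,3,11(13)-trien-12,6α-olide | C=C[C@]1(COC(C)=O)C[C@@H](O)[C@H]2C(=C)C(=O)O[C@@H]2[C@H]1C(=C)COCc1ccc(OC)cc1 | intermediate
40 | ethyl 2-(hydroxymethyl)prop-2-enoate | C=C(CO)C(=O)OCC | starting material
41 | ethyl 2-{[(tert-butyldimethylsilyl)oxy]methyl}prop-2-enoate | C=C(CO[Si](C)(C)C(C)(C)C)C(=O)OCC | intermediate
42 | 2-{[(tert-butyldimethylsilyl)oxy]methyl}prop-2-enoic acid | C=C(CO[Si](C)(C)C(C)(C)C)C(=O)O | intermediate
43 | 14-acetoxy-8α-{2-[(TBS-oxy)methyl]acryloyloxy}-15-(PMB-oxy)elema-1,3,11(13)-trien-12,6α-olide | C=C[C@]1(COC(C)=O)C[C@H](OC(=O)C(=C)CO[Si](C)(C)C(C)(C)C)[C@H]2C(=C)C(=O)O[C@@H]2[C@H]1C(=C)COCc1ccc(OC)cc1 | intermediate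
44 | 14-acetoxy-15-hydroxy-8α-{2-[(TBS-oxy)methyl]acryloyloxy}elema-1,3,11(13)-trien-12,6α-olide | C=C[C@]1(COC(C)=O)C[C@H](OC(=O)C(=C)CO[Si](C)(C)C(C)(C)C)[C@H]2C(=C)C(=O)O[C@@H]2[C@H]1C(=C)CO | intermediate
45 | 14-acetoxy-15-oxo-8α-{2-[(TBS-oxy)methyl]acryloyloxy}elema-1,3,11(13)-trien-12,6α-olide | C=C[C@]1(COC(C)=O)C[C@H](OC(=O)C(=C)CO[Si](C)(C)C(C)(C)C)[C@H]2C(=C)C(=O)O[C@@H]2[C@H]1C(=C)C=O | intermediate
46 | 14-acetoxy-8α-[2-(hydroxymethyl)acryloyloxy]-15-oxoelema-1,3,11(13)-trien-12,6α-olide (5αH,6βH,7αH; CNP0185525.1) | C=C[C@]1(COC(C)=O)C[C@H](OC(=O)C(=C)CO)[C@H]2C(=C)C(=O)O[C@@H]2[C@H]1C(=C)C=O | target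

**Totals and risks**

Total step count: 23. Longest linear sequence: 20 steps (steps 1–6, 8–17, 20–23); steps 7, 18 and 19 make the two side fragments.

Steps most likely to fail:

Step 10. The γ-deprotonation of the ethylidene lactone may be incomplete or unselective, or the silyloxydiene may be lost to side reactions before the [3,3] shift, so that ring contraction and quaternary-center formation do not occur together. The fallback separates the two events; it sets out from 12 (with cuprate 18) and comes back to the route at 26. Conjugate addition of 18 to 12 with a proton quench would give the saturated lactone F1. Its simple silyl ketene acetal (LiN(iPr)2, TBSCl, then 90 °C) would undergo the same ring contraction without a dienolate, and mild hydrolysis of the silyl ester (K2CO3, MeOH–H2O) would give the cyclohexenecarboxylic acid F2. Me3SiCHN2 would give the methyl ester F3. Its ester enolate (LiN(iPr)2, −78 °C) should add acetaldehyde anti to the neighbouring C-5 branch to give the quaternary aldol F4. Dehydration with the Burgess reagent can only go toward the methyl group and would give the vinyl ester F5, which LiAlH4 reduces to 26.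

Step 20. The axial alkoxyphosphonium ion may eliminate to a cyclohexene, or may not form at all at the hindered axial alcohol, instead of undergoing substitution. The fallback sets out from 39 and comes back at 43. ClCH2SO2Cl and pyridine would give the 8β-chloromethanesulfonate F6. The caesium salt of acid 42 (Cs2CO3, 18-crown-6, toluene, 80 °C) would displace it with inversion, a sulfonate displacement that is known to work on hindered secondary alcohols where the Mitsunobu reaction fails.

Step 12. The radical may add to the 1,1-disubstituted alkene as well as to the enol silane, or the C-6 OMOM group may be lost by β-elimination during base equilibration. The fallback sets out from 27 and comes back at 28. Cu(acac)2-catalysed cyclopropanation of the electron-rich enol silane with ethyl diazoacetate would give the siloxycyclopropane ester F7. Ring opening with Et3N·3HF would give the γ-keto ester 28, which is equilibrated to 29 as in step 12.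

**Further compounds**

F1 | step 10 | (4R,5R,6S)-4-{3-[(4-methoxybenzyl)oxy]prop-1-en-2-yl}-5-(methoxymethoxy)-6-[1-(TBS-oxy)ethenyl]tetrahydro-2H-pyran-2-one | C=C(O[Si](C)(C)C(C)(C)C)[C@H]1OC(=O)C[C@H](C(=C)COCc2ccc(OC)cc2)[C@H]1OCOC
F2 | step 10 | cyclohexenecarboxylic acid: C-10 β-CO2H and α-H, otherwise as 26 | OC(=O)[C@H]1CC(O[Si](C)(C)C(C)(C)C)=C[C@H](OCOC)[C@H]1C(=C)COCc1ccc(OC)cc1
F3 | step 10 | methyl ester of F2 | COC(=O)[C@H]1CC(O[Si](C)(C)C(C)(C)C)=C[C@H](OCOC)[C@H]1C(=C)COCc1ccc(OC)cc1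
F4 | step 10 | quaternary aldol: C-10 β-CO2Me and α-(1-hydroxyethyl), carbinol epimers | COC(=O)[C@@]1(C(C)O)CC(O[Si](C)(C)C(C)(C)C)=C[C@H](OCOC)[C@H]1C(=C)COCc1ccc(OC)cc1
F5 | step 10 | vinyl ester: C-10 β-CO2Me and α-vinyl, otherwise as 26 | COC(=O)[C@@]1(C=C)CC(O[Si](C)(C)C(C)(C)C)=C[C@H](OCOC)[C@H]1C(=C)COCc1ccc(OC)cc1
F7 | step 12 | siloxycyclopropane ester: ethyl cyclopropanecarboxylate fused across C-7 and C-8 of 27 (C-8 OTBS), cyclopropane stereoisomers | CCOC(=O)C1C2[C@H](OCOC)[C@@H](C(=C)COCc3ccc(OC)cc3)[C@@](C=C)(CO[Si](c3ccccc3)(c3ccccc3)C(C)(C)C)CC12O[Si](C)(C)C(C)(C)C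
F6 | step 20 | 8β-chloromethanesulfonate of 39 | C=C[C@]1(COC(C)=O)C[C@@H](OS(=O)(=O)CCl)[C@H]2C(=C)C(=O)O[C@@H]2[C@H]1C(=C)COCc1ccc(OC)cc1
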